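**Plan**

- Labdane numbering is used: ring A = C1–C5/C10, ring B = C5–C10, side chain C11–C16 (C15 = carboxyl), C17 on C8, C18/C19 on C4, C20 on C10. Retrosynthesis: after redox correction at C3/C6 and deprotection, the decalin is cut at C9–C10 and C4–C5 to an acyclic epoxy tetraene; the chain is then cut at C9–C11, C8–C17, C6–C7 and C3=C4.
- Forward chain assembly: geranyl acetate gives C1–C3, C5, C6, C10, C20; Z-olefination adds C4/C18/C19; propargylation adds C7–C9; methylmagnesiation adds C17; Negishi coupling adds C11–C16; epoxidation follows.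
- Rings: one Lewis-acid cascade closes ring A first (C4–C5) and ring B last (C9–C10).
- Enabling feature: ring B holds a tetrasubstituted C8=C9 alkene beside the quaternary C10, the mark of a C8 cation formed when C9 attacks a C10 cation. A Me3Si group on C9 of the open chain makes the collapse to C8=C9 regiospecific, and the C6 oxygen rides equatorial.
- Stereochemistry: the oxirane (C3/C4, Sharpless) dictates the chair–chair fold and so C5 and C10, with C19 axial from the Z-alkene. C6 (S, catalytic propargylation) is the matched centre. C3 and C6 are finally reset to 3α/6β by oxidation to the 3,6-dione and hindered-hydride reduction.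

Key step: step 14

Remark: the bisphosphine antipode in step 5 is taken to be the one that delivers the S carbinol; compounds 4, 8 and 13 are purchased. TBS = tert-butyldimethylsilyl, TBDPS = tert-butyldiphenylsilyl.

**Route**

Step 1
Reactants: 1 geranyl acetate
Product: 3 (2E)-3-methyl-6-oxohex-2-en-1-yl acetate, via 6,7-epoxygeranyl acetate 2 (not isolated)
Conditions: mCPBA, CH2Cl2, 0 °C; crude epoxide, then H5IO6, THF–H2O, 0 °C to rt
Reagents that add atoms: 3-chloroperoxybenzoic acid (mCPBA), OOC(=O)c1cccc(Cl)c1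
Why: Prilezhaev epoxidation picks the electron-rich distal trisubstituted alkene over the acetoxy-deactivated allylic one, and periodic acid then hydrolyses the epoxide and cleaves the glycol (Malaprade cleavage) to the aldehyde without touching the E-alkene.

Step 2
Reactants: 3 (2E)-3-methyl-6-oxohex-2-en-1-yl acetate; 4 ethyl 2-[bis(2,2,2-trifluoroethoxy)phosphoryl]propanoate
Product: 5 ethyl (2Z,6E)-8-acetoxy-2,6-dimethylocta-2,6-dienoate
Conditions: KN(SiMe3)2, 18-crown-6, THF, −78 °C
Reagents that add atoms: none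
Why: Still–Gennari olefination: the trifluoroethyl phosphonate collapses from the kinetic adduct, so the trisubstituted Z-enoate (ester cis to the chain) should form, the geometry that later places C19 axial on C4.

Step 3
Reactants: 5 ethyl (2Z,6E)-8-acetoxy-2,6-dimethylocta-2,6-dienoate
Product: 6 ethyl (2Z,6E)-8-hydroxy-2,6-dimethylocta-2,6-dienoate
Conditions: K2CO3 (cat.), EtOH, 0 °C to rt
Reagents that add atoms: none
Why: Base-catalysed transesterification removes the unhindered allylic acetate, while exchange at the conjugated ethyl ester is degenerate in ethanol.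

Step 4
Reactants: 6 ethyl (2Z,6E)-8-hydroxy-2,6-dimethylocta-2,6-dienoate
Product: 7 ethyl (2Z,6E)-2,6-dimethyl-8-oxoocta-2,6-dienoate
Conditions: MnO2 (excess), CH2Cl2, rt
Reagents that add atoms: none
Why: Manganese dioxide oxidises only the allylic alcohol and should give the E-enal without isomerisation (allylic oxidation).

Step 5
Reactants: 7 ethyl (2Z,6E)-2,6-dimethyl-8-oxoocta-2,6-dienoate; 8 4,4,5,5-tetramethyl-2-[3-(trimethylsilyl)prop-2-yn-1-yl]-1,3,2-dioxaborolane
Product: 9 ethyl (2Z,6E,8S)-8-hydroxy-2,6-dimethyl-11-(trimethylsilyl)undeca-2,6-dien-10-ynoate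
Conditions: Cu(O2CCHMe2)2 (5 mol %), LiOtBu (10 mol %), MeO-BIBOP-type chiral bisphosphine (6 mol %), THF, −30 °C; aqueous work-up
Reagents that add atoms: none
Why: Copper-catalysed enantioselective propargylation: boron-to-copper exchange gives an allenylcopper that adds 1,2 to the aldehyde through a cyclic SE2' transition state, so the silylalkyne is returned and the ligand sets the S configuration at the new carbinol (C6 in labdane numbering).

Step 6
Reactants: 9 ethyl (2Z,6E,8S)-8-hydroxy-2,6-dimethyl-11-(trimethylsilyl)undeca-2,6-dien-10-ynoate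
Product: 10 ethyl (2Z,6E,8S)-8-[(tert-butyldimethylsilyl)oxy]-2,6-dimethyl-11-(trimethylsilyl)undeca-2,6-dien-10-ynoate
Conditions: TBSCl, imidazole, DMF, rt
Reagents that add atoms: tert-butyldimethylsilyl chloride, CC(C)(C)[Si](C)(C)Cl
Why: Silyl ether formation masks the secondary allylic alcohol so that it neither directs the later epoxidation nor binds the Lewis acid.

Step 7
Reactants: 10 ethyl (2Z,6E,8S)-8-[(tert-butyldimethylsilyl)oxy]-2,6-dimethyl-11-(trimethylsilyl)undeca-2,6-dien-10-ynoate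
Product: 11 (2Z,6E,8S)-8-[(tert-butyldimethylsilyl)oxy]-2,6-dimethyl-11-(trimethylsilyl)undeca-2,6-dien-10-yn-1-ol
Conditions: i-Bu2AlH (2.5 equiv), CH2Cl2, −78 °C; Rochelle-salt work-up
Reagents that add atoms: none
Why: i-Bu2AlH reduces the conjugated ester in the 1,2 sense to the Z-allylic alcohol (hydride reduction) and leaves the silyl ether and the silylalkyne alone.

Step 8
Reactants: 11 (2Z,6E,8S)-8-[(tert-butyldimethylsilyl)oxy]-2,6-dimethyl-11-(trimethylsilyl)undeca-2,6-dien-10-yn-1-ol
Product: 12 (2Z,6E,8S,10E)-8-[(tert-butyldimethylsilyl)oxy]-11-iodo-2,6,10-trimethyl-11-(trimethylsilyl)undeca-2,6,10-trien-1-ol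
Conditions: MeMgBr (4 equiv), Ni(acac)2 (10 mol %), Me3Al (10 mol %), THF, rt; then I2, −78 to 0 °C
Reagents that add atoms: methylmagnesium bromide, C[Mg]Br; iodine, II
Why: Nickel-catalysed syn-carbomagnesiation of an alkynylsilane puts methyl on the carbon remote from silicon (C8) and magnesium on the silicon-bearing carbon (C9), and iodinolysis with retention fixes Si cis to C7; the free hydroxyl is carried as its magnesium alkoxide and the quench is made early to limit isomerisation of the α-silyl alkenylmagnesium.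

Step 9
Reactants: 13 tert-butyl(but-3-yn-1-yloxy)dimethylsilane
Product: 14 methyl (2E)-5-[(tert-butyldimethylsilyl)oxy]-3-methylpent-2-enoate
Conditions: Me3Al (2 equiv), Cp2ZrCl2 (0.25 equiv), CH2Cl2, 0 °C to rt; then ClCO2Me, 0 °C to rt
Reagents that add atoms: trimethylaluminium, C[Al](C)C; methyl chloroformate, COC(=O)Cl
Why: Zirconium-catalysed carboalumination (Negishi) adds methyl and aluminium syn with aluminium at the terminal carbon, and acylation of the alkenylalane with retention should give the E-3-methyl enoate.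

Step 10
Reactants: 14 methyl (2E)-5-[(tert-butyldimethylsilyl)oxy]-3-methylpent-2-enoate
Product: 15 methyl (2E)-5-bromo-3-methylpent-2-enoate
Conditions: Ph3PBr2, CH2Cl2, 0 °C to rt
Reagents that add atoms: dibromotriphenylphosphorane, BrP(Br)(c1ccccc1)(c1ccccc1)c1ccccc1
Why: Dibromotriphenylphosphorane activates the silyl ether oxygen and bromide displaces it at the primary carbon (Appel-type SN2), which saves a separate desilylation.

Step 11
Reactants: 12 (2Z,6E,8S,10E)-8-[(tert-butyldimethylsilyl)oxy]-11-iodo-2,6,10-trimethyl-11-(trimethylsilyl)undeca-2,6,10-trien-1-ol; 15 methyl (2E)-5-bromo-3-methylpent-2-enoate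
Product: 17 methyl (2E,6Z,9S,10E,14Z)-9-[(tert-butyldimethylsilyl)oxy]-16-hydroxy-3,7,11,15-tetramethyl-6-(trimethylsilyl)hexadeca-2,6,10,14-tetraenoate, via alkylzinc bromide 16 (not isolated)
Conditions: 15, Zn dust, LiCl, THF, 50 °C; then 12, Pd(dppf)Cl2 (5 mol %), THF, 50 °C (3 equiv of zinc reagent)
Reagents that add atoms: none
Why: LiCl-assisted zinc insertion gives an ester-tolerant alkylzinc, and Negishi coupling at the iodo(silyl)alkene proceeds with retention, so C11 ends trans to C7 and silicon stays cis to C7; the excess reagent covers the free hydroxyl.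

Step 12
Reactants: 17 methyl (2E,6Z,9S,10E,14Z)-9-[(tert-butyldimethylsilyl)oxy]-16-hydroxy-3,7,11,15-tetramethyl-6-(trimethylsilyl)hexadeca-2,6,10,14-tetraenoate
Product: 18 methyl (2E,6Z,9S,10E)-9-[(tert-butyldimethylsilyl)oxy]-13-[(2S,3R)-3-(hydroxymethyl)-3-methyloxiran-2-yl]-3,7,11-trimethyl-6-(trimethylsilyl)trideca-2,6,10-trienoate
Conditions: Ti(OiPr)4 (20 mol %), D-(−)-diethyl tartrate (24 mol %), t-BuOOH, 4 Å molecular sieves, CH2Cl2, −20 °C
Reagents that add atoms: tert-butyl hydroperoxide, CC(C)(C)OO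
Why: Sharpless asymmetric epoxidation touches only the alkene that carries the free allylic hydroxyl, and with D-(−)-tartrate oxygen is delivered to the face of this Z-allylic alcohol that gives the (2S,3R)-oxirane, that is C3 S and C4 R.

Step 13
Reactants: 18 methyl (2E,6Z,9S,10E)-9-[(tert-butyldimethylsilyl)oxy]-13-[(2S,3R)-3-(hydroxymethyl)-3-methyloxiran-2-yl]-3,7,11-trimethyl-6-(trimethylsilyl)trideca-2,6,10-trienoate
Product: 19 methyl (2E,6Z,9S,10E)-9-[(tert-butyldimethylsilyl)oxy]-13-[(2S,3R)-3-{[(tert-butyldiphenylsilyl)oxy]methyl}-3-methyloxiran-2-yl]-3,7,11-trimethyl-6-(trimethylsilyl)trideca-2,6,10-trienoate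
Conditions: TBDPSCl, imidazole, CH2Cl2, 0 °C to rt
Reagents that add atoms: tert-butyldiphenylsilyl chloride, CC(C)(C)[Si](Cl)(c1ccccc1)c1ccccc1
Why: Silylation of the primary alcohol gives a non-participating, weakly basic ether that survives the Lewis acid and stays distinguishable from the C6 silyl ether.

Step 14
Reactants: 19 methyl (2E,6Z,9S,10E)-9-[(tert-butyldimethylsilyl)oxy]-13-[(2S,3R)-3-{[(tert-butyldiphenylsilyl)oxy]methyl}-3-methyloxiran-2-yl]-3,7,11-trimethyl-6-(trimethylsilyl)trideca-2,6,10-trienoate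
Product: 20 methyl (13E)-6α-[(tert-butyldimethylsilyl)oxy]-19-[(tert-butyldiphenylsilyl)oxy]-3β-hydroxylabda-8,13-dien-15-oate
Conditions: MeAlCl2 (3 equiv), CH2Cl2 (0.005 M), −78 °C; Et3N–MeOH quench, aqueous work-up
Reagents that add atoms: none
Why: Proposed new method: MeAlCl2 activates the oxirane, the C5=C10 π-bond opens it at the tertiary carbon C4 with inversion (6-endo closure of ring A through a chair), the resulting C10 cation is captured at C9, the silicon-bearing carbon of the Z-alkenylsilane, in a second 6-endo closure (ring B, chair, anti addition across C5=C10, hence the trans-decalin), and the β-silyl C8 cation loses Me3Si+ to chloride so that the alkene can only appear at C8=C9; the closest known reaction types are the Lewis-acid epoxy-polyene bicyclisation and the endocyclic vinylsilane-terminated cation–olefin cyclisation, here combined on a tetrasubstituted alkenylsilane. C3 (retained) and C4 (inverted) come from the oxirane, so the hydroxyl is equatorial (3β) and the Z-derived C19 is axial (4β); C5 and C10 follow from the E geometry of C5=C10 and the chair–chair fold that the oxirane selects; the C6 silyloxy group sits equatorial in that fold, so the S centre is the matched one. The step needs opening at C4 and not C3 (tertiary centre with backside π-participation), attack at C9 and not C8 (only C9 attack gives a tertiary cation that is also β to silicon, whereas C8 attack would give an α-silyl cation in a five-membered ring), and silyl loss faster than proton loss (Si cis to C7 lets the C–Si bond align with the empty orbital as ring B flattens). The weakly basic silyl ethers at C6 and C19 should neither chelate aluminium nor ionise at −78 °C.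

Step 15
Reactants: 20 methyl (13E)-6α-[(tert-butyldimethylsilyl)oxy]-19-[(tert-butyldiphenylsilyl)oxy]-3β-hydroxylabda-8,13-dien-15-oate
Product: 21 methyl (13E)-19-[(tert-butyldiphenylsilyl)oxy]-3β,6α-dihydroxylabda-8,13-dien-15-oate
Conditions: HF (48 % aq.), MeCN, 0 °C to rt
Reagents that add atoms: none
Why: Acidic fluoride desilylation discriminates by silyl group, so the tert-butyldimethylsilyl ether at C6 should cleave well before the neopentyl tert-butyldiphenylsilyl ether at C19.

Step 16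
Reactants: 21 methyl (13E)-19-[(tert-butyldiphenylsilyl)oxy]-3β,6α-dihydroxylabda-8,13-dien-15-oate
Product: 22 methyl (13E)-19-[(tert-butyldiphenylsilyl)oxy]-3,6-dioxolabda-8,13-dien-15-oate
Conditions: Dess–Martin periodinane (3 equiv), NaHCO3, CH2Cl2, 0 °C to rt; used crude
Reagents that add atoms: none
Why: Dess–Martin oxidation converts both secondary alcohols into ketones under buffered, non-enolising conditions, so the β,γ-unsaturated C6 ketone should not move into conjugation and the trans ring fusion at C5 is the stable one.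

Step 17
Reactants: 22 methyl (13E)-19-[(tert-butyldiphenylsilyl)oxy]-3,6-dioxolabda-8,13-dien-15-oate
Product: 23 methyl (13E)-19-[(tert-butyldiphenylsilyl)oxy]-3α,6β-dihydroxylabda-8,13-dien-15-oate
Conditions: LiBH(s-Bu)3 (3 equiv), THF, −78 to −40 °C; aqueous NH4Cl
Reagents that add atoms: none
Why: Bulky-hydride reduction follows the equatorial trajectory at both ketones: at C3 this gives the axial 3α-alcohol, and at C6, where the β face is closed by the 1,3-diaxial C20 methyl and C19 methylene, hydride enters from the α face and gives the axial 6β-alcohol.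

Step 18
Reactants: 23 methyl (13E)-19-[(tert-butyldiphenylsilyl)oxy]-3α,6β-dihydroxylabda-8,13-dien-15-oate
Product: 25 (13E)-3α,6β,19-trihydroxylabda-8,13-dien-15-oic acid, via triol methyl ester 24 (not isolated)
Conditions: Bu4NF, THF, 50 °C; then LiOH, THF–MeOH–H2O, 40 °C; 1 M HCl to pH 4 at 0 °C
Reagents that add atoms: lithium hydroxide, [Li+].[OH-]
Why: Fluoride removes the last silyl ether and hydroxide saponifies the methyl ester (acyl substitution), with no stereocentre α to a carbonyl and an E-enoate that is stable to base.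

**Compound list**

1 | geranyl acetate, (2E)-3,7-dimethylocta-2,6-dien-1-yl acetate | CC(C)=CCC/C(C)=C/COC(C)=O | starting material
2 | 6,7-epoxygeranyl acetate (racemic), (2E)-5-(3,3-dimethyloxiran-2-yl)-3-methylpent-2-en-1-yl acetate | CC1(C)OC1CC/C(C)=C/COC(C)=O | intermediate
3 | (2E)-3-methyl-6-oxohex-2-en-1-yl acetate | O=CCC/C(C)=C/COC(C)=O | intermediate
4 | ethyl 2-[bis(2,2,2-trifluoroethoxy)phosphoryl]propanoate | CCOC(=O)C(C)P(=O)(OCC(F)(F)F)OCC(F)(F)F | starting material
5 | ethyl (2Z,6E)-8-acetoxy-2,6-dimethylocta-2,6-dienoate | CCOC(=O)/C(C)=C\CC/C(C)=C/COC(C)=O | intermediate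
6 | ethyl (2Z,6E)-8-hydroxy-2,6-dimethylocta-2,6-dienoate | CCOC(=O)/C(C)=C\CC/C(C)=C/CO | intermediate
7 | ethyl (2Z,6E)-2,6-dimethyl-8-oxoocta-2,6-dienoate | CCOC(=O)/C(C)=C\CC/C(C)=C/C=O | intermediate
8 | 4,4,5,5-tetramethyl-2-[3-(trimethylsilyl)prop-2-yn-1-yl]-1,3,2-dioxaborolane | C[Si](C)(C)C#CCB1OC(C)(C)C(C)(C)O1 | starting material
9 | ethyl (2Z,6E,8S)-8-hydroxy-2,6-dimethyl-11-(trimethylsilyl)undeca-2,6-dien-10-ynoate | CCOC(=O)/C(C)=C\CC/C(C)=C/[C@@H](O)CC#C[Si](C)(C)C | intermediate
10 | ethyl (2Z,6E,8S)-8-[(tert-butyldimethylsilyl)oxy]-2,6-dimethyl-11-(trimethylsilyl)undeca-2,6-dien-10-ynoate | CCOC(=O)/C(C)=C\CC/C(C)=C/[C@@H](O[Si](C)(C)C(C)(C)C)CC#C[Si](C)(C)C | intermediate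
11 | (2Z,6E,8S)-8-[(tert-butyldimethylsilyl)oxy]-2,6-dimethyl-11-(trimethylsilyl)undeca-2,6-dien-10-yn-1-ol | OC/C(C)=C\CC/C(C)=C/[C@@H](O[Si](C)(C)C(C)(C)C)CC#C[Si](C)(C)C | intermediate
12 | (2Z,6E,8S,10E)-8-[(tert-butyldimethylsilyl)oxy]-11-iodo-2,6,10-trimethyl-11-(trimethylsilyl)undeca-2,6,10-trien-1-ol | OC/C(C)=C\CC/C(C)=C/[C@@H](O[Si](C)(C)C(C)(C)C)C/C(C)=C(/I)[Si](C)(C)C | intermediate
13 | tert-butyl(but-3-yn-1-yloxy)dimethylsilane | C#CCCO[Si](C)(C)C(C)(C)C | starting material
14 | methyl (2E)-5-[(tert-butyldimethylsilyl)oxy]-3-methylpent-2-enoate | COC(=O)/C=C(\C)CCO[Si](C)(C)C(C)(C)C | intermediate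
15 | methyl (2E)-5-bromo-3-methylpent-2-enoate | COC(=O)/C=C(\C)CCBr | intermediate
16 | bromo[(3E)-5-methoxy-3-methyl-5-oxopent-3-en-1-yl]zinc | COC(=O)/C=C(\C)CC[Zn]Br | intermediate
17 | methyl (2E,6Z,9S,10E,14Z)-9-[(tert-butyldimethylsilyl)oxy]-16-hydroxy-3,7,11,15-tetramethyl-6-(trimethylsilyl)hexadeca-2,6,10,14-tetraenoate | OC/C(C)=C\CC/C(C)=C/[C@@H](O[Si](C)(C)C(C)(C)C)C/C(C)=C(/CC/C(C)=C/C(=O)OC)[Si](C)(C)C | intermediate
18 | methyl (2E,6Z,9S,10E)-9-[(tert-butyldimethylsilyl)oxy]-13-[(2S,3R)-3-(hydroxymethyl)-3-methyloxiran-2-yl]-3,7,11-trimethyl-6-(trimethylsilyl)trideca-2,6,10-trienoate | OC[C@@]1(C)O[C@H]1CC/C(C)=C/[C@@H](O[Si](C)(C)C(C)(C)C)C/C(C)=C(/CC/C(C)=C/C(=O)OC)[Si](C)(C)C | intermediate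
19 | methyl (2E,6Z,9S,10E)-9-[(tert-butyldimethylsilyl)oxy]-13-[(2S,3R)-3-{[(tert-butyldiphenylsilyl)oxy]methyl}-3-methyloxiran-2-yl]-3,7,11-trimethyl-6-(trimethylsilyl)trideca-2,6,10-trienoate | CC(C)(C)[Si](c1ccccc1)(c1ccccc1)OC[C@@]1(C)O[C@H]1CC/C(C)=C/[C@@H](O[Si](C)(C)C(C)(C)C)C/C(C)=C(/CC/C(C)=C/C(=O)OC)[Si](C)(C)C | intermediate
20 | methyl (13E)-6α-[(tert-butyldimethylsilyl)oxy]-19-[(tert-butyldiphenylsilyl)oxy]-3β-hydroxylabda-8,13-dien-15-oate (3S,4S,5R,6S,10S) | CC1=C(CC/C(C)=C/C(=O)OC)[C@@]2(C)CC[C@H](O)[C@](C)(CO[Si](c3ccccc3)(c3ccccc3)C(C)(C)C)[C@@H]2[C@@H](O[Si](C)(C)C(C)(C)C)C1 | intermediate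
21 | methyl (13E)-19-[(tert-butyldiphenylsilyl)oxy]-3β,6α-dihydroxylabda-8,13-dien-15-oate | CC1=C(CC/C(C)=C/C(=O)OC)[C@@]2(C)CC[C@H](O)[C@](C)(CO[Si](c3ccccc3)(c3ccccc3)C(C)(C)C)[C@@H]2[C@@H](O)C1 | intermediate
22 | methyl (13E)-19-[(tert-butyldiphenylsilyl)oxy]-3,6-dioxolabda-8,13-dien-15-oate (4S,5R,10S) | CC1=C(CC/C(C)=C/C(=O)OC)[C@@]2(C)CCC(=O)[C@](C)(CO[Si](c3ccccc3)(c3ccccc3)C(C)(C)C)[C@@H]2C(=O)C1 | intermediate
23 | methyl (13E)-19-[(tert-butyldiphenylsilyl)oxy]-3α,6β-dihydroxylabda-8,13-dien-15-oate (3R,4S,5R,6R,10S) | CC1=C(CC/C(C)=C/C(=O)OC)[C@@]2(C)CC[C@@H](O)[C@](C)(CO[Si](c3ccccc3)(c3ccccc3)C(C)(C)C)[C@@H]2[C@H](O)C1 | intermediate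
24 | methyl (13E)-3α,6β,19-trihydroxylabda-8,13-dien-15-oate | CC1=C(CC/C(C)=C/C(=O)OC)[C@@]2(C)CC[C@@H](O)[C@](C)(CO)[C@@H]2[C@H](O)C1 | intermediate
25 | (13E)-3α,6β,19-trihydroxylabda-8,13-dien-15-oic acid, (2E)-5-[(4R,4aR,5S,6R,8aS)-4,6-dihydroxy-5-(hydroxymethyl)-2,5,8a-trimethyl-3,4,4a,5,6,7,8,8a-octahydronaphthalen-1-yl]-3-methylpent-2-enoic acid | CC1=C(CC/C(C)=C/C(=O)O)[C@@]2(C)CC[C@@H](O)[C@](C)(CO)[C@@H]2[C@H](O)C1 | target

**Step count**

Total: 18 steps. Longest linear sequence: 16 steps (steps 1–8 and 11–18); steps 9–10 make the side-chain fragment.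

**Steps most likely to fail**

Step 14 (Proposed new method). The C10 cation may be lost by proton elimination before it reaches the crowded silicon-bearing carbon, so the cascade stops after ring A; the oxirane may also rearrange, or the allylic silyl ether may ionise. The fallback uses known chemistry and drops silicon. It sets out from 11 and comes back at 20.
- K2CO3 in MeOH removes the alkyne silyl group and gives (2Z,6E,8S)-8-[(tert-butyldimethylsilyl)oxy]-2,6-dimethylundeca-2,6-dien-10-yn-1-ol F1.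
- Zirconium-catalysed carboalumination (Me3Al, Cp2ZrCl2) followed by I2 gives the E-iodide (2Z,6E,8S,10E)-8-[(tert-butyldimethylsilyl)oxy]-11-iodo-2,6,10-trimethylundeca-2,6,10-trien-1-ol F2.
- Negishi coupling with 16 gives the silicon-free tetraenol methyl (2E,6E,9S,10E,14Z)-9-[(tert-butyldimethylsilyl)oxy]-16-hydroxy-3,7,11,15-tetramethylhexadeca-2,6,10,14-tetraenoate F3.
- Sharpless epoxidation as in step 12 gives the epoxy alcohol F4, and silylation as in step 13 gives its tert-butyldiphenylsilyl ether F5.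
- MeAlCl2 then effects the known epoxy-polyene bicyclisation ended by proton loss. It should give 20 together with the C7=C8 isomer methyl (13E)-6α-[(tert-butyldimethylsilyl)oxy]-19-[(tert-butyldiphenylsilyl)oxy]-3β-hydroxylabda-7,13-dien-15-oate F6 and the exocyclic isomer methyl (13E)-6α-[(tert-butyldimethylsilyl)oxy]-19-[(tert-butyldiphenylsilyl)oxy]-3β-hydroxylabda-8(17),13-dien-15-oate F7.
- Iodine-catalysed equilibration in warm benzene should move F6 and F7 toward the tetrasubstituted alkene 20, with the remainder separated on AgNO3-impregnated silica.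

Step 8. The α-silyl alkenylmagnesium may isomerise before iodination, which would erode the Si-cis-to-C7 geometry that step 14 needs, and low-valent nickel with a Grignard reagent may attack the allylic C–O bonds. The fallback exchanges the carbomagnesiation for a zirconium-catalysed carboalumination and iodinolysis (Me3Al, Cp2ZrCl2, then I2 at −30 °C as soon as the alkyne is consumed). This is a different carbometalation manifold, without Grignard reagent or nickel. It sets out from 11, comes back at 12 and makes no new compound.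

Step 17. Facial selectivity at C3 may be poor because the axial C19 silyloxymethyl group crowds the equatorial trajectory, and the hindered C6 ketone may enolise toward C7 and drift into conjugation before it is reduced. The fallback turns C19 from a shield into a director. It sets out from 22 and comes back at 24.
- HF·pyridine removes the C19 silyl group and gives methyl (13E)-19-hydroxy-3,6-dioxolabda-8,13-dien-15-oate F8.
- Evans–Saksena reduction (Me4NBH(OAc)3, MeCN–AcOH, −20 °C) delivers hydride from the boron bound to the axial C19 oxygen to the β face of C3 and should give methyl (13E)-3α,19-dihydroxy-6-oxolabda-8,13-dien-15-oate F9.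
- NaBH4 in MeOH at 0 °C then reduces the C6 ketone from the open α face to give 24, which is saponified as in step 18.

**Further compounds**

F1 | step 14 | (2Z,6E,8S)-8-[(tert-butyldimethylsilyl)oxy]-2,6-dimethylundeca-2,6-dien-10-yn-1-ol | OC/C(C)=C\CC/C(C)=C/[C@@H](O[Si](C)(C)C(C)(C)C)CC#C
F2 | step 14 | (2Z,6E,8S,10E)-8-[(tert-butyldimethylsilyl)oxy]-11-iodo-2,6,10-trimethylundeca-2,6,10-trien-1-ol | OC/C(C)=C\CC/C(C)=C/[C@@H](O[Si](C)(C)C(C)(C)C)C/C(C)=C/I
F3 | step 14 | methyl (2E,6E,9S,10E,14Z)-9-[(tert-butyldimethylsilyl)oxy]-16-hydroxy-3,7,11,15-tetramethylhexadeca-2,6,10,14-tetraenoate | OC/C(C)=C\CC/C(C)=C/[C@@H](O[Si](C)(C)C(C)(C)C)C/C(C)=C/CC/C(C)=C/C(=O)OC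
F4 | step 14 | methyl (2E,6E,9S,10E)-9-[(tert-butyldimethylsilyl)oxy]-13-[(2S,3R)-3-(hydroxymethyl)-3-methyloxiran-2-yl]-3,7,11-trimethyltrideca-2,6,10-trienoate | OC[C@@]1(C)O[C@H]1CC/C(C)=C/[C@@H](O[Si](C)(C)C(C)(C)C)C/C(C)=C/CC/C(C)=C/C(=O)OC
F5 | step 14 | methyl (2E,6E,9S,10E)-9-[(tert-butyldimethylsilyl)oxy]-13-[(2S,3R)-3-{[(tert-butyldiphenylsilyl)oxy]methyl}-3-methyloxiran-2-yl]-3,7,11-trimethyltrideca-2,6,10-trienoate | CC(C)(C)[Si](c1ccccc1)(c1ccccc1)OC[C@@]1(C)O[C@H]1CC/C(C)=C/[C@@H](O[Si](C)(C)C(C)(C)C)C/C(C)=C/CC/C(C)=C/C(=O)OC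
F6 | step 14 | methyl (13E)-6α-[(tert-butyldimethylsilyl)oxy]-19-[(tert-butyldiphenylsilyl)oxy]-3β-hydroxylabda-7,13-dien-15-oate (9α-H) | CC=1[C@H](CC/C(C)=C/C(=O)OC)[C@@]2(C)CC[C@H](O)[C@](C)(CO[Si](c3ccccc3)(c3ccccc3)C(C)(C)C)[C@@H]2[C@@H](O[Si](C)(C)C(C)(C)C)C1
F7 | step 14 | methyl (13E)-6α-[(tert-butyldimethylsilyl)oxy]-19-[(tert-butyldiphenylsilyl)oxy]-3β-hydroxylabda-8(17),13-dien-15-oate (9α-H) | C=C1[C@H](CC/C(C)=C/C(=O)OC)[C@@]2(C)CC[C@H](O)[C@](C)(CO[Si](c3ccccc3)(c3ccccc3)C(C)(C)C)[C@@H]2[C@@H](O[Si](C)(C)C(C)(C)C)C1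
F0 | step 8 | none | none
F8 | step 17 | methyl (13E)-19-hydroxy-3,6-dioxolabda-8,13-dien-15-oate | CC1=C(CC/C(C)=C/C(=O)OC)[C@@]2(C)CCC(=O)[C@](C)(CO)[C@@H]2C(=O)C1
F9 | step 17 | methyl (13E)-3α,19-dihydroxy-6-oxolabda-8,13-dien-15-oate | CC1=C(CC/C(C)=C/C(=O)OC)[C@@]2(C)CC[C@@H](O)[C@](C)(CO)[C@@H]2C(=O)C1
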